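**Plan**

- The retrosynthesis masks both phenols as triisopropylsilyl (TIPS) ethers and first cuts the C3–C3a bond of the 2,3-dihydrobenzofuran. C3 is a benzylic ring carbon bearing CH2OH, so C3 and its CH2–O are the internal carbon and the CH2–O of a terminal oxirane, and C3a is an aryl anion made from a C3a bromide.
- The C2–O1 aryl ether is cut next into a guaiacyl epoxy alcohol and a 2-bromo-6-methoxyphenol that already carries the furofuran. The furofuran is cut at its two benzylic C–O bonds and at the two C–C bonds that join a butenolide to a syringyl acyl anion and to an aldehyde derived from 5-bromovanillin.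
- Forward, the two furofuran rings arise first (tandem conjugate addition–aldol, reduction, acid-mediated double cyclisation), then the ether link is made, then the dihydrofuran ring closes last, then the silyl groups are removed.
- The furofuran bridgeheads come from (5R)-5-menthyloxybutenolide by anti,anti addition, and its benzylic centres from exo-selective cation capture. C2 of the dihydrobenzofuran comes from a Sharpless kinetic resolution followed by Mitsunobu inversion, and C3 from inversion at the oxirane carbon, which makes the ring cis.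

Key step: step 12

Assumption: the (5R)-menthyloxybutenolide used in step 4 is treated as a purchasable chiral building block, and the benzylic carbinol centres formed in steps 4 and 6 are left as epimer mixtures because step 7 passes through planar benzylic cations.

**Route**

Step 1
Reactants: 1 syringaldehyde
Product: 2 4-(1,3-dithian-2-yl)-2,6-dimethoxyphenol
Conditions: propane-1,3-dithiol, BF3·OEt2 (cat.), CH2Cl2, 0 °C to rt
Reagents that add atoms: propane-1,3-dithiol, SCCCS
Why: Lewis-acid-promoted thioacetalisation turns the formyl carbon into a latent acyl anion (Corey–Seebach umpolung) and leaves the phenol untouched.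

Step 2
Reactants: 2 4-(1,3-dithian-2-yl)-2,6-dimethoxyphenol
Product: 3 [4-(1,3-dithian-2-yl)-2,6-dimethoxyphenoxy]triisopropylsilane
Conditions: TIPSCl, imidazole, 4-(dimethylamino)pyridine (cat.), DMF, 50 °C
Reagents that add atoms: triisopropylsilyl chloride, CC(C)[Si](Cl)(C(C)C)C(C)C
Why: Imidazole-promoted silylation of the hindered phenol installs a silyl ether that tolerates organolithium reagents, hydride and mild acid and is removed by fluoride only at the end.

Step 3
Reactants: 4 5-bromovanillin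
Product: 5 2-bromo-4-formyl-6-methoxyphenyl pivalate
Conditions: pivaloyl chloride, Et3N, 4-(dimethylamino)pyridine (cat.), CH2Cl2, 0 °C to rt
Reagents that add atoms: pivaloyl chloride, CC(C)(C)C(=O)Cl
Why: O-acylation gives a hindered ester that survives the enolate aldol of step 4 and is cleaved by the hydride of step 6, so the bromophenol needs no separate deprotection.

Step 4
Reactants: 3 [4-(1,3-dithian-2-yl)-2,6-dimethoxyphenoxy]triisopropylsilane; 5 2-bromo-4-formyl-6-methoxyphenyl pivalate; 6 (5R)-5-[(1R,2S,5R)-menthyloxy]furan-2(5H)-one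
Product: 9 (3S,4R,5R)-3-[(3-bromo-5-methoxy-4-pivaloyloxyphenyl)(hydroxy)methyl]-4-{2-[3,5-dimethoxy-4-(triisopropylsilyloxy)phenyl]-1,3-dithian-2-yl}-5-[(1R,2S,5R)-menthyloxy]dihydrofuran-2(3H)-one as a mixture of carbinol epimers, via 2-lithio-1,3-dithiane 7 (not isolated), via lithium lactone enolate 8 (not isolated)
Conditions: n-BuLi (1.0 equiv), THF, −78 °C; then 6, −78 °C; then 5, −78 °C; aq. NH4Cl
Reagents that add atoms: none
Why: Tandem Michael addition–aldol reaction in which the lithiated dithiane adds 1,4 to the butenolide anti to the C5 menthyloxy group (sets C4 as R) and the resulting lactone enolate is trapped by aldehyde 5 anti to the new C4 substituent (sets C3 as S); placing the aryl bromide on the aldehyde partner keeps it away from n-BuLi.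

Step 5
Reactants: 9 the dithiane aldol lactone
Product: 10 (3S,4R,5R)-3-[(3-bromo-5-methoxy-4-pivaloyloxyphenyl)(hydroxy)methyl]-4-[3,5-dimethoxy-4-(triisopropylsilyloxy)benzoyl]-5-[(1R,2S,5R)-menthyloxy]dihydrofuran-2(3H)-one
Conditions: HgO, BF3·OEt2, THF/H2O, rt
Reagents that add atoms: water, O
Why: Thiophile-assisted hydrolysis of the dithioacetal by divalent mercury unmasks the aryl ketone under conditions that should leave the lactone acetal, pivalate, silyl ether and aryl bromide intact.

Step 6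
Reactants: 10 the keto lactone
Product: 11 (2R,3R)-2-[(3-bromo-4-hydroxy-5-methoxyphenyl)(hydroxy)methyl]-3-{[3,5-dimethoxy-4-(triisopropylsilyloxy)phenyl](hydroxy)methyl}butane-1,4-diol as a mixture of benzylic epimers
Conditions: LiAlH4, THF, 0 °C to rt
Reagents that add atoms: none
Why: Global hydride reduction converts the ketone to a benzylic alcohol, opens the lactone acetal to the 1,4-diol with loss of menthol and cleaves the pivalate to the phenol, while the two backbone stereocentres are not touched.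

Step 7
Reactants: 11 the pentaol
Product: 12 2-bromo-4-{(1S,3aR,4S,6aR)-4-[3,5-dimethoxy-4-(triisopropylsilyloxy)phenyl]tetrahydro-1H,3H-furo[3,4-c]furan-1-yl}-6-methoxyphenol
Conditions: (+)-camphor-10-sulfonic acid (cat.), 4 Å molecular sieves, CH2Cl2/THF, 0 °C to rt
Reagents that add atoms: none
Why: Acid-mediated double cyclodehydration (SN1 etherification through a p-quinone methide on the phenol side and a p-silyloxybenzyl cation on the other) lets each primary hydroxyl capture the benzylic cation of the other branch, the (R,R) backbone fixing the cis ring fusion and attack anti to the neighbouring ring substituent placing both aryl groups exo, so the epimeric carbinols should converge.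

Step 8
Reactants: 13 vanillin
Product: 14 3-methoxy-4-(triisopropylsilyloxy)benzaldehyde
Conditions: TIPSCl, imidazole, DMF, rt
Reagents that add atoms: triisopropylsilyl chloride, CC(C)[Si](Cl)(C(C)C)C(C)C
Why: Standard phenol silylation gives the protecting group needed to withstand t-BuLi in step 12 and to come off with fluoride in step 13.

Step 9
Reactants: 14 3-methoxy-4-(triisopropylsilyloxy)benzaldehyde; 15 vinylmagnesium bromide
Product: 16 rac-1-[3-methoxy-4-(triisopropylsilyloxy)phenyl]prop-2-en-1-ol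
Conditions: THF, −78 to 0 °C; aq. NH4Cl
Reagents that add atoms: none
Why: Grignard 1,2-addition to the aryl aldehyde gives the racemic secondary allylic alcohol required for the kinetic resolution.

Step 10
Reactants: 16 rac-1-[3-methoxy-4-(triisopropylsilyloxy)phenyl]prop-2-en-1-ol
Product: 17 (S)-[3-methoxy-4-(triisopropylsilyloxy)phenyl][(2R)-oxiran-2-yl]methanol (erythro)
Conditions: Ti(OiPr)4 (0.1 equiv), diisopropyl L-(+)-tartrate (0.15 equiv), t-BuOOH (0.45 equiv), 4 Å molecular sieves, CH2Cl2, −20 °C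
Reagents that add atoms: tert-butyl hydroperoxide, CC(C)(C)OO
Why: In this Sharpless kinetic resolution (Katsuki–Sharpless epoxidation) the L-(+)-tartrate catalyst should epoxidise the (R)-enantiomer of 16 much faster and anti to the aryl group, so the sub-stoichiometric oxidant gives the erythro epoxy alcohol with an (R)-oxirane carbon; the unchanged carbinol centre is named S only because the oxiranyl group now outranks the aryl group.

Step 11
Reactants: 12 the furofuran bromophenol; 17 the erythro epoxy alcohol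
Product: 18 (R)-[3-methoxy-4-(triisopropylsilyloxy)phenyl][(2R)-oxiran-2-yl]methyl 2-bromo-6-methoxy-4-{(1S,3aR,4S,6aR)-4-[3,5-dimethoxy-4-(triisopropylsilyloxy)phenyl]tetrahydro-1H,3H-furo[3,4-c]furan-1-yl}phenyl ether (threo)
Conditions: PPh3, DIAD, toluene, 0 °C to rt
Reagents that add atoms: none
Why: In this Mitsunobu etherification the acidic 2,6-disubstituted phenol displaces the alkoxyphosphonium group by SN2 with inversion at the benzylic carbinol, turning the erythro alcohol into the threo (R,R) ether; the electron-withdrawing oxiranyl group and the non-polar solvent disfavour ionisation, and the epoxide is inert to the reagents.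

Step 12
Reactants: 18 the threo bromoaryl epoxy ether
Product: 20 {(2S,3S)-5-{(1S,3aR,4S,6aR)-4-[3,5-dimethoxy-4-(triisopropylsilyloxy)phenyl]tetrahydro-1H,3H-furo[3,4-c]furan-1-yl}-7-methoxy-2-[3-methoxy-4-(triisopropylsilyloxy)phenyl]-2,3-dihydro-1-benzofuran-3-yl}methanol, via aryllithium 19 (not isolated)
Conditions: t-BuLi (2.1 equiv), THF/Et2O, −78 °C, then warm to −20 °C; aq. NH4Cl
Reagents that add atoms: none
Why: Bromine–lithium exchange at C3a is faster at −78 °C than any deprotonation and the second equivalent of t-BuLi destroys the t-BuBr formed, so aryllithium 19 should form cleanly and, on warming, open the oxirane at its internal carbon by intramolecular SN2 attack, releasing the primary lithium alkoxide that becomes the C3 hydroxymethyl group. The closest known reaction type is the Parham cyclisation (cyclialkylation) of o-lithioaryl ethers onto tethered epoxides, which gives 3-(hydroxymethyl)-2,3-dihydrobenzofurans. The dihydrofuran ring (O1, C2, C3, C3a, C7a) closes in the 5-exo-tet mode, the breaking oxirane C–O bond lying outside the new ring. The only new stereocentre, C3, is set by inversion at the (R)-oxirane carbon while C2 is a spectator, so the threo relationship of 18 is carried stereospecifically into the cis (2S,3S) ring of 20. The step needs exo opening to beat 6-endo opening to a 3-chromanol and needs the labile cis benzylic aryl ether to survive; the first is secured by the five-atom tether, which allows a collinear backside approach only at the internal carbon, and the second by the absence of any acid or benzylic cation.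

Step 13
Reactants: 20 the bis-TIPS ether
Product: 21 4-[(2S,3S)-3-(hydroxymethyl)-5-{(1S,3aR,4S,6aR)-4-(4-hydroxy-3,5-dimethoxyphenyl)tetrahydro-1H,3H-furo[3,4-c]furan-1-yl}-7-methoxy-2,3-dihydro-1-benzofuran-2-yl]-2-methoxyphenol (CNP0126146.1)
Conditions: Bu4NF, AcOH (1:1), THF, 0 °C
Reagents that add atoms: none
Why: Fluoride-mediated cleavage of both aryl silyl ethers is buffered with acetic acid so that no free phenoxide can open the cis ring through a quinone methide and epimerise C2.

**Compound list**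

1 | syringaldehyde | COc1cc(C=O)cc(OC)c1O | starting material
2 | 4-(1,3-dithian-2-yl)-2,6-dimethoxyphenol | COc1cc(C2SCCCS2)cc(OC)c1O | intermediate
3 | [4-(1,3-dithian-2-yl)-2,6-dimethoxyphenoxy]triisopropylsilane | COc1cc(C2SCCCS2)cc(OC)c1O[Si](C(C)C)(C(C)C)C(C)C | intermediate
4 | 5-bromovanillin | COc1cc(C=O)cc(Br)c1O | starting material
5 | 2-bromo-4-formyl-6-methoxyphenyl pivalate | COc1cc(C=O)cc(Br)c1OC(=O)C(C)(C)C | intermediate
6 | (5R)-5-[(1R,2S,5R)-menthyloxy]furan-2(5H)-one | O=C1C=C[C@H](O[C@@H]2C[C@H](C)CC[C@H]2C(C)C)O1 | starting material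
7 | 2-lithio-2-[3,5-dimethoxy-4-(triisopropylsilyloxy)phenyl]-1,3-dithiane (not isolated) | [Li]C1(c2cc(OC)c(O[Si](C(C)C)(C(C)C)C(C)C)c(OC)c2)SCCCS1 | intermediate
8 | lithium enolate of (4R,5R)-4-{2-[3,5-dimethoxy-4-(triisopropylsilyloxy)phenyl]-1,3-dithian-2-yl}-5-menthyloxydihydrofuran-2(3H)-one (not isolated) | [Li]OC1=C[C@@H](C2(c3cc(OC)c(O[Si](C(C)C)(C(C)C)C(C)C)c(OC)c3)SCCCS2)[C@H](O[C@@H]2C[C@H](C)CC[C@H]2C(C)C)O1 | intermediate
9 | (3S,4R,5R)-3-[(3-bromo-5-methoxy-4-pivaloyloxyphenyl)(hydroxy)methyl]-4-{2-[3,5-dimethoxy-4-(triisopropylsilyloxy)phenyl]-1,3-dithian-2-yl}-5-menthyloxydihydrofuran-2(3H)-one, carbinol epimers | O=C1O[C@@H](O[C@@H]2C[C@H](C)CC[C@H]2C(C)C)[C@H](C2(c3cc(OC)c(O[Si](C(C)C)(C(C)C)C(C)C)c(OC)c3)SCCCS2)[C@H]1C(O)c1cc(OC)c(OC(=O)C(C)(C)C)c(Br)c1 | intermediate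
10 | (3S,4R,5R)-3-[(3-bromo-5-methoxy-4-pivaloyloxyphenyl)(hydroxy)methyl]-4-[3,5-dimethoxy-4-(triisopropylsilyloxy)benzoyl]-5-menthyloxydihydrofuran-2(3H)-one, carbinol epimers | O=C1O[C@@H](O[C@@H]2C[C@H](C)CC[C@H]2C(C)C)[C@H](C(=O)c2cc(OC)c(O[Si](C(C)C)(C(C)C)C(C)C)c(OC)c2)[C@H]1C(O)c1cc(OC)c(OC(=O)C(C)(C)C)c(Br)c1 | intermediate
11 | (2R,3R)-2-[(3-bromo-4-hydroxy-5-methoxyphenyl)(hydroxy)methyl]-3-{[3,5-dimethoxy-4-(triisopropylsilyloxy)phenyl](hydroxy)methyl}butane-1,4-diol, benzylic epimers | OC[C@H](C(O)c1cc(OC)c(O)c(Br)c1)[C@H](CO)C(O)c1cc(OC)c(O[Si](C(C)C)(C(C)C)C(C)C)c(OC)c1 | intermediate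
12 | 2-bromo-4-{(1S,3aR,4S,6aR)-4-[3,5-dimethoxy-4-(triisopropylsilyloxy)phenyl]tetrahydro-1H,3H-furo[3,4-c]furan-1-yl}-6-methoxyphenol | COc1cc([C@H]2OC[C@H]3[C@@H]2CO[C@@H]3c2cc(OC)c(O[Si](C(C)C)(C(C)C)C(C)C)c(OC)c2)cc(Br)c1O | intermediate
13 | vanillin | COc1cc(C=O)ccc1O | starting material
14 | 3-methoxy-4-(triisopropylsilyloxy)benzaldehyde | COc1cc(C=O)ccc1O[Si](C(C)C)(C(C)C)C(C)C | intermediate
15 | vinylmagnesium bromide | C=C[Mg]Br | starting material
16 | rac-1-[3-methoxy-4-(triisopropylsilyloxy)phenyl]prop-2-en-1-ol | COc1cc(C(O)C=C)ccc1O[Si](C(C)C)(C(C)C)C(C)C | intermediate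
17 | (S)-[3-methoxy-4-(triisopropylsilyloxy)phenyl][(2R)-oxiran-2-yl]methanol (erythro) | COc1cc([C@H](O)[C@H]2CO2)ccc1O[Si](C(C)C)(C(C)C)C(C)C | intermediate
18 | threo epoxy ether: (R)-[3-methoxy-4-(triisopropylsilyloxy)phenyl][(2R)-oxiran-2-yl]methyl ether of phenol 12 | COc1cc([C@@H](Oc3c(OC)cc([C@H]4OC[C@H]5[C@@H]4CO[C@@H]5c4cc(OC)c(O[Si](C(C)C)(C(C)C)C(C)C)c(OC)c4)cc3Br)[C@H]2CO2)ccc1O[Si](C(C)C)(C(C)C)C(C)C | intermediate
19 | aryllithium from 18, lithium in place of bromine at C3a (not isolated) | COc1cc([C@@H](Oc3c(OC)cc([C@H]4OC[C@H]5[C@@H]4CO[C@@H]5c4cc(OC)c(O[Si](C(C)C)(C(C)C)C(C)C)c(OC)c4)cc3[Li])[C@H]2CO2)ccc1O[Si](C(C)C)(C(C)C)C(C)C | intermediate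
20 | bis-TIPS ether of the target, (2S,3S)-cis-2,3-dihydrobenzofuran-3-ylmethanol | COc1cc([C@H]2Oc3c(OC)cc([C@H]4OC[C@H]5[C@@H]4CO[C@@H]5c4cc(OC)c(O[Si](C(C)C)(C(C)C)C(C)C)c(OC)c4)cc3[C@H]2CO)ccc1O[Si](C(C)C)(C(C)C)C(C)C | intermediate
21 | CNP0126146.1, 4-[(2S,3S)-3-(hydroxymethyl)-5-{(1S,3aR,4S,6aR)-4-(4-hydroxy-3,5-dimethoxyphenyl)tetrahydro-1H,3H-furo[3,4-c]furan-1-yl}-7-methoxy-2,3-dihydro-1-benzofuran-2-yl]-2-methoxyphenol | COc1cc([C@H]2Oc3c(OC)cc([C@H]4OC[C@H]5[C@@H]4CO[C@@H]5c4cc(OC)c(O)c(OC)c4)cc3[C@H]2CO)ccc1O | target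

**Step count**

Total: 13 steps. Longest linear sequence: 9 steps (1, 2, 4, 5, 6, 7, 11, 12, 13).

**Steps most likely to fail**

Step 12. After the exchange, the aryllithium may abstract the doubly activated C2–H of its own benzylic ether faster than it opens the oxirane, or the congested cis-forming transition state may let opening at the terminal carbon compete. The fallback sets out from 14 and 12 and comes back at 20, and it closes the same ring through the C2–C3 bond instead.
- Aldehyde 14 would be reduced (NaBH4, MeOH) to [3-methoxy-4-(triisopropylsilyloxy)phenyl]methanol F1.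
- F1 would be joined to phenol 12 (PPh3, DIAD, THF) to give the aryl benzyl ether F2.
- Palladium-catalysed coupling of the bromide with the zinc enolate of tert-butyl acetate (BrZnCH2CO2t-Bu, Pd(dba)2, P(t-Bu)3, THF, rt) would give the tert-butyl arylacetate F3.
- Diazo transfer (4-acetamidobenzenesulfonyl azide, DBU, MeCN) would give the tert-butyl aryldiazoacetate F4.
- Intramolecular carbenoid insertion into the benzylic O–CH2 bond under dirhodium tetrakis[N-phthaloyl-(R)-tert-leucinate], Rh2(R-PTTL)4, or its mirror-image catalyst if that proves matched, is a reaction type known to give cis-2-aryl-2,3-dihydrobenzofuran-3-carboxylates. It would give the cis tert-butyl (2S,3R)-2,3-dihydrobenzofuran-3-carboxylate F5.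
- LiAlH4 (Et2O, −40 to 0 °C) would reduce F5 to 20.

Step 11. The alkoxyphosphonium salt may ionise at the electron-rich benzylic carbon, which would erode the inversion and give erythro/threo mixtures, or the di-ortho-substituted phenol may attack too slowly. The fallback sets out from 14, uses 12, and comes back at 18; both stereocentres are then set by SN2 steps under basic conditions.
- Horner–Wadsworth–Emmons olefination of 14 (triethyl phosphonoacetate, NaH, THF) would give ethyl (E)-3-[3-methoxy-4-(triisopropylsilyloxy)phenyl]prop-2-enoate F6.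
- DIBAL-H would give (E)-3-[3-methoxy-4-(triisopropylsilyloxy)phenyl]prop-2-en-1-ol F7.
- Katsuki–Sharpless epoxidation (Ti(OiPr)4, diethyl L-(+)-tartrate, t-BuOOH, CH2Cl2, −20 °C) would give {(2S,3S)-3-[3-methoxy-4-(triisopropylsilyloxy)phenyl]oxiran-2-yl}methanol F8.
- Phenol 12 would open F8 at the benzylic carbon with inversion (Cs2CO3, DMF, 60 °C) to give the (2S,3R)-3-aryl-3-aryloxypropane-1,2-diol F9.
- Selective acetylation of the primary hydroxyl (AcCl, 2,4,6-collidine, CH2Cl2, −78 °C) would give the primary monoacetate F10.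
- Mesylation of the secondary hydroxyl (MsCl, Et3N) would give the secondary mesylate F11.
- K2CO3 in MeOH would remove the acetate, and the primary alkoxide would displace the mesylate with inversion at C2 to give 18.

Step 10. The rate difference between the enantiomers may be too small at the conversion needed, or the titanium catalyst may open the electron-rich benzylic epoxy alcohol, either of which lowers the enantiomeric purity of 17. The fallback sets out from 16 and comes back at 17.
- Acylation of 16 with vinyl acetate, catalysed by immobilised Candida antarctica lipase B (hexane/t-BuOMe, rt), should acylate the (R)-alcohol selectively to (R)-1-[3-methoxy-4-(triisopropylsilyloxy)phenyl]prop-2-enyl acetate F12.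
- After separation from the (S)-alcohol, methanolysis (K2CO3, MeOH) would give (R)-1-[3-methoxy-4-(triisopropylsilyloxy)phenyl]prop-2-en-1-ol F13.
- The matched epoxidation of F13 (Ti(OiPr)4, diisopropyl L-(+)-tartrate, t-BuOOH, CH2Cl2, −20 °C) is then a diastereoselective reaction that can be run to full conversion and would give 17.

**Further compounds**

F1 | step 12 | [3-methoxy-4-(triisopropylsilyloxy)phenyl]methanol | COc1cc(CO)ccc1O[Si](C(C)C)(C(C)C)C(C)C
F2 | step 12 | 3-methoxy-4-(triisopropylsilyloxy)benzyl ether of phenol 12 | COc1cc(COc3c(OC)cc([C@H]4OC[C@H]5[C@@H]4CO[C@@H]5c4cc(OC)c(O[Si](C(C)C)(C(C)C)C(C)C)c(OC)c4)cc3Br)ccc1O[Si](C(C)C)(C(C)C)C(C)C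
F3 | step 12 | tert-butyl arylacetate from F2, CH2CO2t-Bu in place of bromine | COc1cc(COc3c(OC)cc([C@H]4OC[C@H]5[C@@H]4CO[C@@H]5c4cc(OC)c(O[Si](C(C)C)(C(C)C)C(C)C)c(OC)c4)cc3CC(=O)OC(C)(C)C)ccc1O[Si](C(C)C)(C(C)C)C(C)C
F4 | step 12 | tert-butyl aryldiazoacetate from F3 | COc1cc(COc3c(OC)cc([C@H]4OC[C@H]5[C@@H]4CO[C@@H]5c4cc(OC)c(O[Si](C(C)C)(C(C)C)C(C)C)c(OC)c4)cc3C(=[N+]=[N-])C(=O)OC(C)(C)C)ccc1O[Si](C(C)C)(C(C)C)C(C)C
F5 | step 12 | tert-butyl (2S,3R)-cis-2,3-dihydrobenzofuran-3-carboxylate corresponding to 20 | COc1cc([C@H]2Oc3c(OC)cc([C@H]4OC[C@H]5[C@@H]4CO[C@@H]5c4cc(OC)c(O[Si](C(C)C)(C(C)C)C(C)C)c(OC)c4)cc3[C@H]2C(=O)OC(C)(C)C)ccc1O[Si](C(C)C)(C(C)C)C(C)C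
F6 | step 11 | ethyl (E)-3-[3-methoxy-4-(triisopropylsilyloxy)phenyl]prop-2-enoate | CCOC(=O)/C=C/c1ccc(O[Si](C(C)C)(C(C)C)C(C)C)c(OC)c1
F7 | step 11 | (E)-3-[3-methoxy-4-(triisopropylsilyloxy)phenyl]prop-2-en-1-ol | OC/C=C/c1ccc(O[Si](C(C)C)(C(C)C)C(C)C)c(OC)c1
F8 | step 11 | {(2S,3S)-3-[3-methoxy-4-(triisopropylsilyloxy)phenyl]oxiran-2-yl}methanol | OC[C@@H]1O[C@H]1c1ccc(O[Si](C(C)C)(C(C)C)C(C)C)c(OC)c1
F9 | step 11 | (2S,3R)-3-[3-methoxy-4-(triisopropylsilyloxy)phenyl]-3-(aryloxy)propane-1,2-diol, aryloxy from phenol 12 | OC[C@H](O)[C@H](Oc3c(OC)cc([C@H]4OC[C@H]5[C@@H]4CO[C@@H]5c4cc(OC)c(O[Si](C(C)C)(C(C)C)C(C)C)c(OC)c4)cc3Br)c1ccc(O[Si](C(C)C)(C(C)C)C(C)C)c(OC)c1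
F10 | step 11 | primary monoacetate of F9 | CC(=O)OC[C@H](O)[C@H](Oc3c(OC)cc([C@H]4OC[C@H]5[C@@H]4CO[C@@H]5c4cc(OC)c(O[Si](C(C)C)(C(C)C)C(C)C)c(OC)c4)cc3Br)c1ccc(O[Si](C(C)C)(C(C)C)C(C)C)c(OC)c1
F11 | step 11 | secondary mesylate of F10 | CC(=O)OC[C@H](OS(C)(=O)=O)[C@H](Oc3c(OC)cc([C@H]4OC[C@H]5[C@@H]4CO[C@@H]5c4cc(OC)c(O[Si](C(C)C)(C(C)C)C(C)C)c(OC)c4)cc3Br)c1ccc(O[Si](C(C)C)(C(C)C)C(C)C)c(OC)c1
F12 | step 10 | (R)-1-[3-methoxy-4-(triisopropylsilyloxy)phenyl]prop-2-enyl acetate | COc1cc([C@H](OC(C)=O)C=C)ccc1O[Si](C(C)C)(C(C)C)C(C)C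
F13 | step 10 | (R)-1-[3-methoxy-4-(triisopropylsilyloxy)phenyl]prop-2-en-1-ol | COc1cc([C@H](O)C=C)ccc1O[Si](C(C)C)(C(C)C)C(C)C
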